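**Remarks on the chemistry (assumptions)**
- The SMILES is read literally: both trisubstituted ring olefins are Z (ring carbons cis), not the E,E geometry common in germacranes.
- Technical 1,5-dimethylcycloocta-1,5-diene contains some 1,6-dimethyl isomer; it is assumed to be removed by fractional distillation before use.
- Acid chloride 12 is used as the racemate, because its stereocentre is lost in the route.

## Structural features

The target is a ten-membered carbocycle, numbered here C1–C10 in the order of the SMILES: C1 carries the acetate, C2=C3 the first olefin (methyl on C3), C4 the free hydroxyl, C5, C6=C7 the second olefin (methyl on C7), C8, C9 the cinnamate and C10 the isopropyl group. Both ring olefins are trisubstituted and Z, and they sit head to tail as a 1,5-diene, C2=C3(Me)–C4–C5–C6=C7(Me). C9, C10 and C1 form a contiguous stereotriad (9S,10R,1S): O1 and O9 are 1,3-anti, and the isopropyl group is cis to O1 and trans to O9 on the ring. C4 (R) is remote from the triad, with its oxygen on the same face as O9. Three secondary oxygens must be told apart as acetate, cinnamate and free alcohol. Fragile points are the C4 alkoxide, which sits on the sp3 carbon of a 1,5-diene (anionic oxy-Cope ring contraction), the 1,3-related esters (acyl migration), and any β-acyloxy carbonyl intermediate (elimination). The real difficulty is the medium ring with two Z trisubstituted olefins, combined with the stereotriad. The key step exploits two facts: C1–C8 with both methyl groups and both Z olefins is the skeleton of the isoprene cyclodimer (1Z,5Z)-1,5-dimethylcycloocta-1,5-diene, and C9–C10 with its isopropyl group, flanked by oxygenated C1 and C9, is a 2-isopropyl-1,3-dicarbonyl unit. The route is therefore a two-carbon ring expansion of the silyl dienol ether of an eight-membered dienone by ketene [2+2] cycloaddition and retro-aldol opening.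

## Logic of the disconnections

**20 to 18 (through 19).** The Si–O4 bond and the acetyl–O1 bond are cut. C4 stays silylated to the end, so that no alkoxide is formed on the 1,5-diene and no basic step meets a free 1,3-diol monoester. The gain is the differentiation of the three oxygens. The demand is acetylation without acyl migration and desilylation without base.

**18 to 16 and 17.** The acyl–O9 bond and the C1–H bond are cut together, since both can come from the aldehyde 17 in one intramolecular hydride transfer. This removes the C1 stereocentre and the ester in one operation and avoids acylating a β-hydroxy ketone under basic conditions. The demand is hemiacetal formation at a hindered alcohol and a chair transition state inside the ten-membered ring that gives the 1,3-anti diol.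

**16 to 15.** The C9–H bond is cut, which turns C10 into a labile 1,3-dicarbonyl methine. Two stereocentres disappear and 15 keeps only C4. The demand is a dynamic reduction under catalyst control that ignores the remote C4, touches only the saturated C9 carbonyl and is slower than epimerisation at C10.

**15 to 11 and 12 (key).** The C8–C9 and C1–C10 bonds are cut and C1–C8 is re-joined. The ten-membered ring contracts to the eight-membered ring and the C9–C10 unit leaves as a ketene derived from 12. This is chosen because the 1,3-dicarbonyl around C10 is the retron of a cyclobutanone retro-aldol. The gain is that no medium ring has to be closed and both Z olefins are inherited from a ring in which they cannot isomerise. The demand is cycloaddition at the siloxy-bearing olefin of 11 with the ketene carbonyl carbon on C8, and ring opening toward C8.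

**11 back to 4 (through 10, 9, 8, 6 and 5).** Only functional groups change. The C1 carbonyl of 10 is traced by 1,3-transposition to the tertiary C3 alcohol of 9, which comes from the C2–C3 epoxide of 5 by opening at C2 and elimination toward C1. The epoxide is placed by the C4 hydroxyl of 4. The gain is that the 1,4-dioxygenated enone reduces to a simple allylic alcohol. The demand is regioselective epoxide opening, elimination away from the carbinol and selective silylation of the secondary hydroxyl.

**4 to 1 (through 3).** The C4–H bond (enantioselective reduction) and the C4–O bond (allylic oxidation) are cut. Hydrocarbon 1 has a twofold axis, so C4 and C8 are equivalent and mono-oxidation gives one constitution. The gain is a commercial material that already holds eight of the ten ring carbons, both methyl groups and both Z olefins. The demand is oxidation at the ring CH2 next to the methyl-bearing olefin carbon, stopped at mono-oxidation.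

## Other disconnections considered

**Alternative 1:** (the first idea) Cut C3–C4. The forward key step would be a Nozaki–Hiyama–Kishi macrocyclisation (CrCl2, NiCl2 cat.) of the acyclic (Z)-vinyl iodide aldehyde A1, which would give 20 and its C4 epimer A2. A ten-membered ring closure carries the full transannular and entropic penalty. C4 would be formed four atoms from the nearest stereocentre with no credible control. A1 needs both Z trisubstituted olefins and the whole triad built in open chain, and contains a β,γ-unsaturated aldehyde. The chosen plan buys the olefins and closes no medium ring.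

**Alternative 2:** Cut C8–C9 and reconnect C1–C6. The forward key step would be the anionic oxy-Cope ring expansion (KH, 18-crown-6) of the 1,2-dialkenylcyclohexenol A3 to the cyclodecadienone A4. Vinyl addition to the parent ketone goes trans to the isopropenyl group, and the chair transition state of a trans-dialkenyl carbinol places the ring bond of C6 equatorial. The new C6=C7 olefin is therefore expected ring-trans, as drawn in A4, and this cannot be corrected later in a ten-membered ring. C10 would also arise by uncontrolled enolate protonation.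

**Alternative 3:** Cut the ring by re-forming C4–C9. The forward key step would be glycol cleavage (Pb(OAc)4) of the cis-fused hexahydronaphthalene-4a,8a-diol A5 to the diketone A6. Both Z olefins would come from cyclohexenes, which is attractive. However, C4 and C9 emerge as ketones, so two of the four stereocentres are erased and must be reset on a flexible ring with opposite facial senses. Both carbonyls are β,γ to the same olefin. A5, with two adjacent tertiary carbinols and two further stereocentres, would take more steps than the eight-membered ketone of the chosen plan.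

Key step: step 9

## Route

Step 1
Reactants: 1 (1Z,5Z)-1,5-dimethylcycloocta-1,5-diene
Product: 3 (2Z,6Z)-2,6-dimethylcycloocta-2,6-dien-1-one, via racemic allylic alcohol 2 (not isolated)
Conditions: SeO2 (0.5 equiv), t-BuOOH, CH2Cl2, rt, to partial conversion; then Dess–Martin periodinane, pyridine, CH2Cl2, 0 °C
Reagents that add atoms: selenium dioxide, O=[Se]=O; tert-butyl hydroperoxide, CC(C)(C)OO
Why: Allylic oxidation with SeO2 (ene reaction, then [2,3]-sigmatropic shift) puts oxygen on the ring CH2 attached to the methyl-bearing olefin carbon, and the twofold axis of 1 makes the two such positions (C4 and C8) identical. Dess–Martin oxidation converges the alcohol/enone mixture on 3; no stereocentre is formed and unreacted 1 is recycled.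

Step 2
Reactants: 3 (2Z,6Z)-2,6-dimethylcycloocta-2,6-dien-1-one
Product: 4 (1R,2Z,6Z)-2,6-dimethylcycloocta-2,6-dien-1-ol
Conditions: (S)-Me-CBS oxazaborolidine [(S)-1-methyl-3,3-diphenyltetrahydro-1H,3H-pyrrolo[1,2-c][1,3,2]oxazaborole] (10 mol %), BH3·SMe2, THF, −20 °C
Reagents that add atoms: none
Why: Corey–Bakshi–Shibata reduction, in which the α-methyl alkenyl arm acts as the large group and the CH2 arm as the small one, so the (S)-catalyst should deliver hydride to give the R carbinol (C4 of the target). The cold, non-basic conditions should leave the β,γ-olefin in place.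

Step 3
Reactants: 4 (1R,2Z,6Z)-2,6-dimethylcycloocta-2,6-dien-1-ol
Product: 5 (1R,2R,4Z,8S)-1,5-dimethyl-9-oxabicyclo[6.1.0]non-4-en-2-ol
Conditions: VO(acac)2 (2 mol %), t-BuOOH, CH2Cl2, 0 °C to rt
Reagents that add atoms: tert-butyl hydroperoxide, CC(C)(C)OO
Why: Hydroxyl-directed vanadium-catalysed epoxidation; the allylic olefin reacts far faster than the remote one, and oxygen is delivered syn to the hydroxyl, as expected for cyclooct-2-enols. The epoxide configuration has no consequence for 20 because C2 and C3 become trigonal again.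

Step 4
Reactants: 5 (1R,2R,4Z,8S)-1,5-dimethyl-9-oxabicyclo[6.1.0]non-4-en-2-ol
Product: 6 (1R,2R,4Z,8R)-1,5-dimethyl-8-(phenylselanyl)cyclooct-4-ene-1,2-diol
Conditions: (PhSe)2, NaBH4, EtOH, rt then reflux
Reagents that add atoms: diphenyl diselenide, c1ccc(cc1)[Se][Se]c1ccccc1
Why: SN2 opening of the trisubstituted epoxide by phenylselenolate at the secondary carbon (C2, inversion), which is also the position distal to the carbinol, leaves the tertiary C3 alcohol.

Step 5
Reactants: 6 (1R,2R,4Z,8R)-1,5-dimethyl-8-(phenylselanyl)cyclooct-4-ene-1,2-diol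
Product: 8 (1R,2S,3Z,6Z)-2,6-dimethylcycloocta-3,6-diene-1,2-diol, via selenoxide 7 (not isolated)
Conditions: mCPBA (1.05 equiv), CH2Cl2, −78 °C; then i-Pr2NH, −78 °C to rt
Reagents that add atoms: none
Why: Selenide oxidation and selenoxide syn-elimination; the only β-hydrogens are on C1 (C3 is fully substituted), so the cis C1=C2 olefin and the tertiary allylic alcohol form regiospecifically. Oxidation of selenium at −78 °C is much faster than epoxidation of the remaining olefin.

Step 6
Reactants: 8 (1R,2S,3Z,6Z)-2,6-dimethylcycloocta-3,6-diene-1,2-diol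
Product: 9 (1S,2Z,5Z,8R)-8-[(tert-butyldimethylsilyl)oxy]-1,5-dimethylcycloocta-2,5-dien-1-ol
Conditions: TBSCl, imidazole, DMF, 0 °C
Reagents that add atoms: tert-butyl(chloro)dimethylsilane, CC(C)(C)[Si](C)(C)Cl
Why: Silylation of the secondary hydroxyl is much faster than that of the tertiary one, and the free tertiary allylic alcohol is needed for the next step.

Step 7
Reactants: 9 (1S,2Z,5Z,8R)-8-[(tert-butyldimethylsilyl)oxy]-1,5-dimethylcycloocta-2,5-dien-1-ol
Product: 10 (2Z,4R,6Z)-4-[(tert-butyldimethylsilyl)oxy]-3,7-dimethylcycloocta-2,6-dien-1-one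
Conditions: pyridinium chlorochromate [C5H5NH][CrO3Cl] (2.5 equiv), Celite, CH2Cl2, rt
Reagents that add atoms: pyridinium chlorochromate, [O-][Cr](=O)(=O)Cl.c1cc[nH+]cc1
Why: Babler–Dauben oxidative transposition, in which the chromate ester of the tertiary allylic alcohol undergoes a [3,3] shift to C1 and is oxidised to the enone. The C3 stereocentre is consumed and C2=C3 is regenerated, cis by ring constraint.

Step 8
Reactants: 10 (2Z,4R,6Z)-4-[(tert-butyldimethylsilyl)oxy]-3,7-dimethylcycloocta-2,6-dien-1-one
Product: 11 tert-butyl{[(1R,2Z,4E,6Z)-2,6-dimethyl-4-[(trimethylsilyl)oxy]cycloocta-2,4,6-trien-1-yl]oxy}dimethylsilane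
Conditions: LiN(i-Pr)2, Me3SiCl (internal quench), THF, −78 °C; used at once
Reagents that add atoms: chlorotrimethylsilane, C[Si](C)(C)Cl
Why: Kinetic α′-deprotonation of the enone at C8, which is also allylic, with in-situ silylation gives the C1=C8 silyl dienol ether. No stereocentre is formed, and the cold, immediate use avoids electrocyclisation of the cyclooctatriene.

Step 9
Reactants: 11 tert-butyl{[(1R,2Z,4E,6Z)-2,6-dimethyl-4-[(trimethylsilyl)oxy]cycloocta-2,4,6-trien-1-yl]oxy}dimethylsilane; 12 2-bromo-3-methylbutanoyl chloride (racemic)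
Product: 15 (4Z,6R,8Z)-6-[(tert-butyldimethylsilyl)oxy]-5,9-dimethyl-2-(propan-2-yl)cyclodeca-4,8-diene-1,3-dione, via bromocyclobutanone 13 (not isolated), via siloxycyclobutanone 14 (not isolated)
Conditions: (i) 12, Et3N, hexane, 0 °C to rt; (ii) Zn, AcOH, i-PrOH–H2O, 0 °C; (iii) Bu4NF, AcOH, THF, 0 °C
Reagents that add atoms: none
Why: Et3N converts 12 into bromo(isopropyl)ketene, whose central carbon is attacked by C8 of 11, and the C10–C1 bond then closes to the cis-fused 3-siloxycyclobutanone 13 (ketene–enol ether [2+2] cycloaddition, the four-membered ring formed in the usual asynchronous [π2s+π2a] mode). The closest known reaction type is the two-carbon ring expansion of cycloalkanone silyl enol ethers with halogenated ketenes, followed by reductive dehalogenation and ring opening to cycloalkane-1,3-diones. Zinc removes bromine from 13, and fluoride then frees the C1 alkoxide of 14, which fragments by retro-aldol cleavage of the shared C1–C8 bond; the ten-membered ring is thus not closed by bond formation but released from the bicyclo[6.2.0]decane, driven by loss of cyclobutane strain. The step needs site selectivity among the three olefins of 11 and the right orientation: C8 is the β-carbon of the enol ether, attack there gives a cation stabilised by oxygen and by the C2=C3 vinyl group, and the tub shape of the cyclooctatriene weakens vinylogous transmission to C6. The direction of ring opening is secured after debromination, because cleavage toward C8 gives a secondary enolate that is also allylic to C6=C7, whereas cleavage toward C10 would give a tertiary one. No stereocentre of 15 has to be controlled here: C1 and C8 of 13 lose their stereogenicity again, C10 remains an epimerising 1,3-dicarbonyl methine, C4 is untouched, and both Z olefins stay locked because they never leave a ring. Acetic acid protonates the dienolate at C8 (kinetic α-protonation), which should keep C6=C7 out of conjugation.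

Step 10
Reactants: 15 (4Z,6R,8Z)-6-[(tert-butyldimethylsilyl)oxy]-5,9-dimethyl-2-(propan-2-yl)cyclodeca-4,8-diene-1,3-dione
Product: 16 (2Z,4R,6Z,9S,10R)-4-[(tert-butyldimethylsilyl)oxy]-9-hydroxy-3,7-dimethyl-10-(propan-2-yl)cyclodeca-2,6-dien-1-one
Conditions: NADPH-dependent ketoreductase (Prelog-selective, chosen from a screening panel), NADP+ (cat.), i-PrOH, phosphate buffer pH 7, DMSO co-solvent, 30 °C
Reagents that add atoms: none
Why: Ketoreductase-catalysed dynamic reductive kinetic resolution of an α-alkyl 1,3-diketone; C10 epimerises through the enol at pH 7 while the enzyme reduces only the saturated C9 carbonyl of one C10 epimer from one face, so 9S and 10R are set together and the remote C4 is overridden. The conjugated C1 carbonyl is expected to be the poorer substrate, and the neutral medium avoids retro-aldol cleavage and olefin migration.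

Step 11
Reactants: 16 (2Z,4R,6Z,9S,10R)-4-[(tert-butyldimethylsilyl)oxy]-9-hydroxy-3,7-dimethyl-10-(propan-2-yl)cyclodeca-2,6-dien-1-one; 17 (2E)-3-phenylprop-2-enal
Product: 18 (1S,2S,3S,4Z,6R,8Z)-6-[(tert-butyldimethylsilyl)oxy]-3-hydroxy-5,9-dimethyl-2-(propan-2-yl)cyclodeca-4,8-dien-1-yl (2E)-3-phenylprop-2-enoate
Conditions: 17 (4 equiv), SmI2 (30 mol %), THF, −10 °C
Reagents that add atoms: none
Why: Evans–Tishchenko reduction, in which the C9 hydroxyl adds to 17 and the samarium-bound hemiacetal transfers its hydride intramolecularly to C1 through a chair six-membered transition state. This should give the 1,3-anti diol (1S) and leave the cinnamoyl group on O9, so ester and stereocentre arrive together without exposing a β-acyloxy ketone to base.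

Step 12
Reactants: 18 (1S,2S,3S,4Z,6R,8Z)-6-[(tert-butyldimethylsilyl)oxy]-3-hydroxy-5,9-dimethyl-2-(propan-2-yl)cyclodeca-4,8-dien-1-yl (2E)-3-phenylprop-2-enoate
Product: 19 (1S,2R,3S,4Z,6R,8Z)-3-(acetyloxy)-6-[(tert-butyldimethylsilyl)oxy]-5,9-dimethyl-2-(propan-2-yl)cyclodeca-4,8-dien-1-yl (2E)-3-phenylprop-2-enoate
Conditions: Ac2O, pyridine, DMAP (cat.), CH2Cl2, 0 °C
Reagents that add atoms: acetic anhydride, CC(=O)OC(C)=O
Why: DMAP-catalysed acetylation of the only free hydroxyl; low temperature and excess anhydride should make acetylation faster than 1,3-migration of the cinnamoyl group. The descriptor at C2 changes only through CIP priorities.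

Step 13
Reactants: 19 (1S,2R,3S,4Z,6R,8Z)-3-(acetyloxy)-6-[(tert-butyldimethylsilyl)oxy]-5,9-dimethyl-2-(propan-2-yl)cyclodeca-4,8-dien-1-yl (2E)-3-phenylprop-2-enoate
Product: 20 (1S,2R,3S,4Z,6R,8Z)-3-(acetyloxy)-6-hydroxy-5,9-dimethyl-2-(propan-2-yl)cyclodeca-4,8-dien-1-yl (2E)-3-phenylprop-2-enoate
Conditions: HF·pyridine, pyridine, THF, 0 °C to rt
Reagents that add atoms: none
Why: Buffered fluoride cleavage of the silyl ether; no alkoxide is generated, so neither acyl migration nor anionic oxy-Cope ring contraction of the C4 oxygen on the 1,5-diene is expected, and the esters are inert.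

## Compound list

1 | (1Z,5Z)-1,5-dimethylcycloocta-1,5-diene | C1/C=C(/C)CC/C=C(/C)C1 | starting material
2 | (2Z,6Z)-2,6-dimethylcycloocta-2,6-dien-1-ol, racemic | C1/C=C(/C)C(O)C/C=C(/C)C1 | intermediate
3 | (2Z,6Z)-2,6-dimethylcycloocta-2,6-dien-1-one | C1/C=C(/C)C(=O)C/C=C(/C)C1 | intermediate
4 | (1R,2Z,6Z)-2,6-dimethylcycloocta-2,6-dien-1-ol | C1/C=C(/C)[C@H](O)C/C=C(/C)C1 | intermediate
5 | (1R,2R,4Z,8S)-1,5-dimethyl-9-oxabicyclo[6.1.0]non-4-en-2-ol | C1[C@@H]2O[C@]2(C)[C@H](O)C/C=C(/C)C1 | intermediate
6 | (1R,2R,4Z,8R)-1,5-dimethyl-8-(phenylselanyl)cyclooct-4-ene-1,2-diol | C1[C@@H]([Se]c2ccccc2)[C@](C)(O)[C@H](O)C/C=C(/C)C1 | intermediate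
7 | (1R,2R,4Z,8R)-1,5-dimethyl-8-(phenylseleninyl)cyclooct-4-ene-1,2-diol (selenium configuration undefined) | C1[C@@H]([Se](=O)c2ccccc2)[C@](C)(O)[C@H](O)C/C=C(/C)C1 | intermediate
8 | (1R,2S,3Z,6Z)-2,6-dimethylcycloocta-3,6-diene-1,2-diol | C1/C=C\[C@](C)(O)[C@H](O)C/C=C1/C | intermediate
9 | (1S,2Z,5Z,8R)-8-[(tert-butyldimethylsilyl)oxy]-1,5-dimethylcycloocta-2,5-dien-1-ol | C1/C=C\[C@](C)(O)[C@H](O[Si](C)(C)C(C)(C)C)C/C=C1/C | intermediate
10 | (2Z,4R,6Z)-4-[(tert-butyldimethylsilyl)oxy]-3,7-dimethylcycloocta-2,6-dien-1-one | O=C1/C=C(/C)[C@H](O[Si](C)(C)C(C)(C)C)C/C=C(/C)C1 | intermediate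
11 | tert-butyl{[(1R,2Z,4E,6Z)-2,6-dimethyl-4-[(trimethylsilyl)oxy]cycloocta-2,4,6-trien-1-yl]oxy}dimethylsilane | C1/C=C(C)\C=C(O[Si](C)(C)C)/C=C(C)\[C@@H]1O[Si](C)(C)C(C)(C)C | intermediate
12 | 2-bromo-3-methylbutanoyl chloride (racemic) | CC(C)C(Br)C(Cl)=O | starting material
13 | (2Z,5R,6Z)-9-bromo-5-[(tert-butyldimethylsilyl)oxy]-2,6-dimethyl-9-(propan-2-yl)-8-[(trimethylsilyl)oxy]bicyclo[6.2.0]deca-2,6-dien-10-one (cis-fused; diastereomers at C1, C8, C9) | O=C1C2/C(C)=C\C[C@@H](O[Si](C)(C)C(C)(C)C)/C(C)=C\C2(O[Si](C)(C)C)C1(Br)C(C)C | intermediate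
14 | (2Z,5R,6Z)-5-[(tert-butyldimethylsilyl)oxy]-2,6-dimethyl-9-(propan-2-yl)-8-[(trimethylsilyl)oxy]bicyclo[6.2.0]deca-2,6-dien-10-one (cis-fused; diastereomers at C1, C8, C9) | O=C1C2/C(C)=C\C[C@@H](O[Si](C)(C)C(C)(C)C)/C(C)=C\C2(O[Si](C)(C)C)C1C(C)C | intermediate
15 | (4Z,6R,8Z)-6-[(tert-butyldimethylsilyl)oxy]-5,9-dimethyl-2-(propan-2-yl)cyclodeca-4,8-diene-1,3-dione (C2 epimers interconvert) | O=C1/C=C(/C)[C@H](O[Si](C)(C)C(C)(C)C)C/C=C(/C)CC(=O)C1C(C)C | intermediate
16 | (2Z,4R,6Z,9S,10R)-4-[(tert-butyldimethylsilyl)oxy]-9-hydroxy-3,7-dimethyl-10-(propan-2-yl)cyclodeca-2,6-dien-1-one | O=C1/C=C(/C)[C@H](O[Si](C)(C)C(C)(C)C)C/C=C(/C)C[C@H](O)[C@H]1C(C)C | intermediate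
17 | (2E)-3-phenylprop-2-enal | O=C/C=C/c1ccccc1 | starting material
18 | (1S,2S,3S,4Z,6R,8Z)-6-[(tert-butyldimethylsilyl)oxy]-3-hydroxy-5,9-dimethyl-2-(propan-2-yl)cyclodeca-4,8-dien-1-yl (2E)-3-phenylprop-2-enoate | O[C@H]1/C=C(/C)[C@H](O[Si](C)(C)C(C)(C)C)C/C=C(/C)C[C@H](OC(=O)/C=C/c2ccccc2)[C@H]1C(C)C | intermediate
19 | (1S,2R,3S,4Z,6R,8Z)-3-(acetyloxy)-6-[(tert-butyldimethylsilyl)oxy]-5,9-dimethyl-2-(propan-2-yl)cyclodeca-4,8-dien-1-yl (2E)-3-phenylprop-2-enoate | CC(=O)O[C@H]1/C=C(/C)[C@H](O[Si](C)(C)C(C)(C)C)C/C=C(/C)C[C@H](OC(=O)/C=C/c2ccccc2)[C@H]1C(C)C | intermediate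
20 | (1S,2R,3S,4Z,6R,8Z)-3-(acetyloxy)-6-hydroxy-5,9-dimethyl-2-(propan-2-yl)cyclodeca-4,8-dien-1-yl (2E)-3-phenylprop-2-enoate | CC(=O)O[C@H]1/C=C(/C)[C@H](O)C/C=C(/C)C[C@H](OC(=O)/C=C/c2ccccc2)[C@H]1C(C)C | target

## Step count and least certain steps

Total step count: 13. Longest linear sequence: 13 steps (1 to 20); 12 and 17 enter directly in steps 9 and 11.

**Step 9 (key step).** The most likely failures are: cycloaddition at the remote C6=C7 end of the trienol ether (vinylogous attack); C-acylation by silyl transfer instead of ring closure, because the bromo(isopropyl) carbon must bond to the fully substituted C1; electrocyclisation of the cyclooctatriene; and γ-protonation of the dienolate, which would move C6=C7 into conjugation. Fallback, setting out from 11 and returning at 15: the smaller and more electrophilic dichloroketene (Cl2CHCOCl, Et3N) would give the dichlorocyclobutanone F1. Zinc in acetic acid would give the siloxycyclobutanone F2, and fluoride would open it to the unsubstituted ring-expanded dione F3. The isopropyl group would then be attached to C10 by Knoevenagel condensation with acetone (TiCl4, pyridine) to the isopropylidene dione F4, and conjugate reduction with a Hantzsch ester would give 15.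

**Step 10.** The enzyme may not accept a ten-membered substrate, may reduce the C1 carbonyl competitively, or may show low facial discrimination, and slow turnover would allow olefin migration in the buffer. Fallback, from 15 back to 16: chelation-controlled reduction with Zn(BH4)2 should give the syn β-hydroxy ketones without absolute control, that is 16 together with its (9R,10S) diastereomer F5. These are diastereomers because of C4 and would be separated by chromatography; F5 would be re-oxidised to 15 with Dess–Martin periodinane and recycled.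

**Step 11.** Hemiacetal formation with a conjugated aldehyde at a hindered alcohol may be slow, hydride transfer through the chair transition state may be disfavoured by the ring, and retro-aldol cleavage of 16 may compete. Fallback, from 16 back to 18: acid-catalysed acylation with cinnamic anhydride and Sc(OTf)3 (to avoid β-elimination) would give the cinnamoyloxy ketone F6. 1,2-Reduction with NaBH4 and CeCl3·7H2O at −78 °C would follow; the C1 epimer F7 would be separated and returned to F6 with MnO2.

**Step 2.** Facial discrimination may be insufficient, because both flanks of the carbonyl are ring carbons of similar size. Fallback, from 3 back to 4: Luche reduction to racemic 2, then kinetic resolution with a lipase (serine hydrolase class, for example lipase B of Candida antarctica) and vinyl acetate. This is expected to acylate the R enantiomer to the acetate F8 and leave the S alcohol F9. Methanolysis of F8 (K2CO3, MeOH) would give 4, and F9 would be re-oxidised to 3.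

**Step 7.** The acidic chromium reagent may cause migration of C6=C7 into conjugation through the doubly activated C8, oxidation of the doubly allylic C8 methylene, or loss of the silyl group. Fallback, from 9 back to 10: non-oxidative 1,3-transposition of the tertiary allylic alcohol with Ph3SiOReO3 (cat.) to the secondary allylic alcohol F10, then neutral oxidation with MnO2.

## Further compounds

F1 | step 9 | (2Z,5R,6Z)-5-[(tert-butyldimethylsilyl)oxy]-9,9-dichloro-2,6-dimethyl-8-[(trimethylsilyl)oxy]bicyclo[6.2.0]deca-2,6-dien-10-one | O=C1C2/C(C)=C\C[C@@H](O[Si](C)(C)C(C)(C)C)/C(C)=C\C2(O[Si](C)(C)C)C1(Cl)Cl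
F2 | step 9 | (2Z,5R,6Z)-5-[(tert-butyldimethylsilyl)oxy]-2,6-dimethyl-8-[(trimethylsilyl)oxy]bicyclo[6.2.0]deca-2,6-dien-10-one | O=C1C2/C(C)=C\C[C@@H](O[Si](C)(C)C(C)(C)C)/C(C)=C\C2(O[Si](C)(C)C)C1
F3 | step 9 | (4Z,6R,8Z)-6-[(tert-butyldimethylsilyl)oxy]-5,9-dimethylcyclodeca-4,8-diene-1,3-dione | O=C1/C=C(/C)[C@H](O[Si](C)(C)C(C)(C)C)C/C=C(/C)CC(=O)C1
F4 | step 9 | (4Z,6R,8Z)-6-[(tert-butyldimethylsilyl)oxy]-5,9-dimethyl-2-(propan-2-ylidene)cyclodeca-4,8-diene-1,3-dione | O=C1/C=C(/C)[C@H](O[Si](C)(C)C(C)(C)C)C/C=C(/C)CC(=O)C1=C(C)C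
F5 | step 10 | (2Z,4R,6Z,9R,10S)-4-[(tert-butyldimethylsilyl)oxy]-9-hydroxy-3,7-dimethyl-10-(propan-2-yl)cyclodeca-2,6-dien-1-one | O=C1/C=C(/C)[C@H](O[Si](C)(C)C(C)(C)C)C/C=C(/C)C[C@@H](O)[C@@H]1C(C)C
F6 | step 11 | (1S,2R,4Z,6R,8Z)-6-[(tert-butyldimethylsilyl)oxy]-5,9-dimethyl-3-oxo-2-(propan-2-yl)cyclodeca-4,8-dien-1-yl (2E)-3-phenylprop-2-enoate | O=C1/C=C(/C)[C@H](O[Si](C)(C)C(C)(C)C)C/C=C(/C)C[C@H](OC(=O)/C=C/c2ccccc2)[C@H]1C(C)C
F7 | step 11 | (1S,2S,3R,4Z,6R,8Z)-6-[(tert-butyldimethylsilyl)oxy]-3-hydroxy-5,9-dimethyl-2-(propan-2-yl)cyclodeca-4,8-dien-1-yl (2E)-3-phenylprop-2-enoate | O[C@@H]1/C=C(/C)[C@H](O[Si](C)(C)C(C)(C)C)C/C=C(/C)C[C@H](OC(=O)/C=C/c2ccccc2)[C@H]1C(C)C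
F8 | step 2 | (1R,2Z,6Z)-2,6-dimethylcycloocta-2,6-dien-1-yl acetate | C1/C=C(/C)[C@H](OC(C)=O)C/C=C(/C)C1
F9 | step 2 | (1S,2Z,6Z)-2,6-dimethylcycloocta-2,6-dien-1-ol | C1/C=C(/C)[C@@H](O)C/C=C(/C)C1
F10 | step 7 | (2Z,4R,6Z)-4-[(tert-butyldimethylsilyl)oxy]-3,7-dimethylcycloocta-2,6-dien-1-ol (C1 epimers) | OC1/C=C(/C)[C@H](O[Si](C)(C)C(C)(C)C)C/C=C(/C)C1
A1 | alternative 1 | (2Z,4R,5R,6S,8Z)-4-(acetyloxy)-2-iodo-8-methyl-11-oxo-5-(propan-2-yl)undeca-2,8-dien-6-yl (2E)-3-phenylprop-2-enoate | O=CC/C=C(/C)C[C@H](OC(=O)/C=C/c1ccccc1)[C@@H](C(C)C)[C@@H](OC(C)=O)/C=C(/C)I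
A2 | alternative 1 | (1S,2R,3S,4Z,6S,8Z)-3-(acetyloxy)-6-hydroxy-5,9-dimethyl-2-(propan-2-yl)cyclodeca-4,8-dien-1-yl (2E)-3-phenylprop-2-enoate (C6 epimer of 20) | CC(=O)O[C@H]1/C=C(/C)[C@@H](O)C/C=C(/C)C[C@H](OC(=O)/C=C/c2ccccc2)[C@H]1C(C)C
A3 | alternative 2 | 4-[(tert-butyldimethylsilyl)oxy]-1-[(1E)-1-(methoxymethoxy)-3-methylbut-1-en-2-yl]-3-methyl-6-(prop-1-en-2-yl)cyclohex-2-en-1-ol (alkenyl groups trans; configuration as in the SMILES) | O[C@@]1(/C(C(C)C)=C/OCOC)C=C(C)[C@H](O[Si](C)(C)C(C)(C)C)C[C@H]1C(C)=C
A4 | alternative 2 | (2Z,4R,6E)-4-[(tert-butyldimethylsilyl)oxy]-9-(methoxymethoxy)-3,7-dimethyl-10-(propan-2-yl)cyclodeca-2,6-dien-1-one (C9 and C10 as delivered by rearrangement and protonation) | O=C1/C=C(/C)[C@H](O[Si](C)(C)C(C)(C)C)C/C=C(\C)CC(OCOC)C1C(C)C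
A5 | alternative 3 | 4a,8a-dihydroxy-4,7-dimethyl-1-(propan-2-yl)-1,2,4a,5,8,8a-hexahydronaphthalen-2-yl acetate (cis ring fusion; C1 and C2 as in 20) | CC(=O)O[C@H]1C=C(C)[C@@]2(O)CC=C(C)C[C@@]2(O)[C@H]1C(C)C
A6 | alternative 3 | (1S,2Z,6Z,10S)-3,7-dimethyl-4,9-dioxo-10-(propan-2-yl)cyclodeca-2,6-dien-1-yl acetate | CC(=O)O[C@H]1/C=C(/C)C(=O)C/C=C(/C)CC(=O)[C@H]1C(C)C
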